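**Retrosynthetic overview**

- Feature: in each nonanoyl chain (C1 = ketone carbon, C9 = benzylic carbon), C1, C2 and C3 together with the 2,6-dihydroxyphenyl ring and one of its phenolic oxygens make up the O1–C2–C3–C4(=O)–C4a…C8a skeleton of a 5-oxygenated chromone. Chain C3 is chromone C2 (the acceptor carbon) and chain C1 is chromone C4.
- Key disconnection: the C3–C4 bond of both chains, made by a two-directional copper conjugate addition of a biaryl bis(6-magnesiohexyl) reagent to two molecules of 5-methoxychromone. The chromanone O1–C2 bonds are then opened by E1cB under hydrogen, and six methyl ethers are cleaved last.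
- The bis-Grignard reagent comes from a biaryl dialdehyde (double Wittig forming C8=C9, hydrogenation, reduction, bromination), and the biaryl bond from a Suzuki–Miyaura coupling.
- Ring order: the four benzene rings are purchased and the biaryl bond is made first. The temporary pyranone ring is closed in a side branch (step 7), no ring closes in the key step, and both pyranone rings are opened again in step 10.

Key step: step 9

Remark on the chemistry: the target has no stereocentre and its doubly ortho-substituted biaryl axis is assumed to rotate freely, so no configuration has to be set. The C2 centres of 14 and 15 form as mixtures and are removed in step 10.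

**Route**

Step 1
Reactants: 1 3-bromo-4,5-dimethoxybenzaldehyde; 2 (2-formyl-4,5-dimethoxyphenyl)boronic acid
Product: 3 2',3',4,5-tetramethoxy-[1,1'-biphenyl]-2,5'-dicarbaldehyde (ring A from 1: OMe at C2' and C3', CHO at C5'; ring B from 2: CHO at C2, OMe at C4 and C5)
Conditions: Pd(OAc)2 (3 mol%), SPhos (6 mol%), K3PO4, toluene/H2O, 90 °C
Reagents that add atoms: none
Why: Suzuki–Miyaura coupling; the electron-poor aryl bromide adds readily to zerovalent palladium and the bulky biarylphosphine should make coupling at the two singly ortho-substituted carbons faster than protodeboronation of the ortho-formyl boronic acid, with both aldehydes tolerated.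

Step 2
Reactants: 3 biaryl dialdehyde; 4 (4-carboxybutyl)triphenylphosphonium bromide
Product: 6 (5Z,5'Z)-6,6'-(2',3',4,5-tetramethoxy-[1,1'-biphenyl]-2,5'-diyl)bis(hex-5-enoic acid) (Z expected as the main geometry, E isomers acceptable), via ylide carboxylate anion 5 (not isolated)
Conditions: 4 (2.6 equiv), KOtBu (5.2 equiv), THF, 0 °C to rt; then 3; 1 M HCl work-up
Reagents that add atoms: none
Why: Wittig olefination with a non-stabilised ylide formed by double deprotonation of the phosphonium acid; it should convert both aryl aldehydes, and the alkene geometry is irrelevant because the double bonds are saturated in step 3.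

Step 3
Reactants: 6 bis(hexenoic acid)
Product: 7 6,6'-(2',3',4,5-tetramethoxy-[1,1'-biphenyl]-2,5'-diyl)dihexanoic acid
Conditions: H2 (1 atm), 10% Pd/C, EtOAc/MeOH, rt
Reagents that add atoms: none
Why: heterogeneous catalytic hydrogenation of two disubstituted styrene-type alkenes; aryl methyl ethers and carboxylic acids are inert under these conditions.

Step 4
Reactants: 7 biaryl dihexanoic acid
Product: 8 6,6'-(2',3',4,5-tetramethoxy-[1,1'-biphenyl]-2,5'-diyl)bis(hexan-1-ol)
Conditions: LiAlH4, THF, 0 °C to reflux; then H2O
Reagents that add atoms: none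
Why: hydride reduction of carboxylic acids to primary alcohols with LiAlH4; nothing else in the molecule is reducible.

Step 5
Reactants: 8 biaryl bis(hexanol)
Product: 9 2,5'-bis(6-bromohexyl)-2',3',4,5-tetramethoxy-1,1'-biphenyl
Conditions: CBr4, PPh3, CH2Cl2, 0 °C to rt
Reagents that add atoms: tetrabromomethane, BrC(Br)(Br)Br
Why: Appel bromination; bromide displaces the primary alkoxyphosphonium by SN2 under neutral conditions that leave the aryl methyl ethers untouched.

Step 6
Reactants: 10 2-hydroxy-6-methoxyacetophenone
Product: 11 (E)-3-(dimethylamino)-1-(2-hydroxy-6-methoxyphenyl)prop-2-en-1-one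
Conditions: DMF-DMA (neat), 95 °C
Reagents that add atoms: N,N-dimethylformamide dimethyl acetal, COC(OC)N(C)C
Why: enaminone formation by condensation of the methyl ketone with the amide acetal, with loss of two molecules of methanol; the E geometry follows from the conjugated push–pull system.

Step 7
Reactants: 11 enaminone
Product: 12 5-methoxychromone (5-methoxy-4H-chromen-4-one)
Conditions: conc. HCl, CH2Cl2, 40 °C
Reagents that add atoms: none
Why: acid-promoted cyclisation of an ortho-hydroxyaryl enaminone; the phenol oxygen adds to the β-carbon (6-endo addition–elimination) and dimethylamine leaves, closing the temporary pyranone ring.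

Step 8
Reactants: 9 biaryl bis(6-bromohexyl) compound
Product: 13 [(2',3',4,5-tetramethoxy-[1,1'-biphenyl]-2,5'-diyl)bis(hexane-6,1-diyl)]bis(magnesium bromide), kept as a titrated THF solution
Conditions: Mg turnings (I2-activated), THF, 45 °C, slow addition of 9
Reagents that add atoms: magnesium, [Mg]
Why: Grignard formation by magnesium insertion into two primary alkyl bromides; slow addition at moderate dilution should hold back Wurtz coupling, and the aryl ethers are inert.

Step 9
Reactants: 13 biaryl bis-Grignard reagent; 12 5-methoxychromone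
Product: 15 2,2'-[(2',3',4,5-tetramethoxy-[1,1'-biphenyl]-2,5'-diyl)bis(hexane-6,1-diyl)]bis(5-methoxychroman-4-one), mixture of stereoisomers at the two C2 centres, via bis(silyl enol ether) 14 (not isolated)
Conditions: 12 (3 equiv), CuBr·SMe2 (0.4 equiv), Me3SiCl (5 equiv), THF, −78 °C, slow addition of 13, then to −30 °C; then 1 M HCl, THF, 0 °C
Reagents that add atoms: chlorotrimethylsilane, C[Si](C)(C)Cl (its Me3Si groups are carried by intermediate 14 only and are lost on hydrolysis)
Why: Each carbon–magnesium end of 13 is transmetallated to monovalent copper, Me3SiCl activates the pyranone carbonyl of 12, the alkylcopper adds at C2 (the β-carbon of the vinylogous ester) and the enolate is held as silyl enol ether 14, which dilute acid hydrolyses to 15. The closest known reaction type is the copper-catalysed, chlorosilane-accelerated conjugate addition of alkyl Grignard reagents to chromones, run here in two directions on one bis-Grignard reagent. No ring is closed: both pyranone rings arrive intact with 12 and the step forms only the C3–C4 bond of each chain. The two new stereocentres (C2 of each chromanone) have no controlling element, since the catalyst is achiral and the biaryl is remote, so 15 is taken on as a stereoisomer mixture that step 10 erases. The step needs 1,4- over 1,2-addition and an enolate that does not expel its aryloxide (the enone so released would take a second alkyl group); copper, the low temperature, slow addition of 13 into excess 12 and immediate O-silylation secure both. The 5-methoxy group sits peri to C4 and leaves C2 unhindered, and the excess of 12 drives both ends to react.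

Step 10
Reactants: 15 bis(2-alkyl-5-methoxychroman-4-one)
Product: 17 9,9'-(2',3',4,5-tetramethoxy-[1,1'-biphenyl]-2,5'-diyl)bis[1-(2-hydroxy-6-methoxyphenyl)nonan-1-one], via ring-opened bis(E-enone) bis(phenoxide) 16 (not isolated)
Conditions: H2 (1–3 atm), 10% Pd/C, KOH (2 M aq., 10 equiv), EtOH/THF, 25–40 °C; then 1 M HCl
Reagents that add atoms: none
Why: Proposed new method: hydroxide reversibly deprotonates C3 of each chromanone and the enolate expels the C2 aryloxide (E1cB, the reverse of a 6-endo oxa-Michael closure); at this pH the open form is held as the 2-acylphenoxide 16, whose E-enone double bond should be hydrogenated on palladium faster than hydroxide adds to it, so the equilibrium drains to the saturated ketone and acidification returns the phenol; the closest known reaction type is the alkaline catalytic hydrogenation of flavanones (2-arylchromanones) to dihydrochalcones, not shown so far for 2-alkylchromanones; both C2 stereocentres disappear.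

Step 11
Reactants: 17 hexamethyl ether bis-ketone
Product: 18 9,9'-(2',3',4,5-tetrahydroxy-[1,1'-biphenyl]-2,5'-diyl)bis[1-(2,6-dihydroxyphenyl)nonan-1-one] (CNP0305015.0)
Conditions: BBr3 (15 equiv), CH2Cl2, −78 °C to rt; then H2O, 0 °C, under argon
Reagents that add atoms: none
Why: Lewis-acid ether cleavage with BBr3 (boron coordinates each ether oxygen and bromide removes the methyl group by SN2); it should free all six phenols, the one ortho to each ketone being assisted by chelation, and the aryl ketones and alkyl chains are inert.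

**Compound list**

1 | 3-bromo-4,5-dimethoxybenzaldehyde | COc1cc(C=O)cc(Br)c1OC | starting material
2 | (2-formyl-4,5-dimethoxyphenyl)boronic acid | COc1cc(C=O)c(B(O)O)cc1OC | starting material
3 | 2',3',4,5-tetramethoxy-[1,1'-biphenyl]-2,5'-dicarbaldehyde | COc1cc(C=O)cc(-c2cc(OC)c(OC)cc2C=O)c1OC | intermediate
4 | (4-carboxybutyl)triphenylphosphonium bromide | [Br-].OC(=O)CCCC[P+](c1ccccc1)(c1ccccc1)c1ccccc1 | starting material
5 | 5-(triphenylphosphoranylidene)pentanoate, ylide carboxylate anion (potassium counter-ion not drawn) | [O-]C(=O)CCCC=P(c1ccccc1)(c1ccccc1)c1ccccc1 | intermediate (not isolated)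
6 | (5Z,5'Z)-6,6'-(2',3',4,5-tetramethoxy-[1,1'-biphenyl]-2,5'-diyl)bis(hex-5-enoic acid), Z,Z drawn, E isomers may accompany it | COc1cc(/C=C\CCCC(=O)O)cc(-c2cc(OC)c(OC)cc2/C=C\CCCC(=O)O)c1OC | intermediate
7 | 6,6'-(2',3',4,5-tetramethoxy-[1,1'-biphenyl]-2,5'-diyl)dihexanoic acid | COc1cc(CCCCCC(=O)O)cc(-c2cc(OC)c(OC)cc2CCCCCC(=O)O)c1OC | intermediate
8 | 6,6'-(2',3',4,5-tetramethoxy-[1,1'-biphenyl]-2,5'-diyl)bis(hexan-1-ol) | COc1cc(CCCCCCO)cc(-c2cc(OC)c(OC)cc2CCCCCCO)c1OC | intermediate
9 | 2,5'-bis(6-bromohexyl)-2',3',4,5-tetramethoxy-1,1'-biphenyl | COc1cc(CCCCCCBr)cc(-c2cc(OC)c(OC)cc2CCCCCCBr)c1OC | intermediate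
10 | 2-hydroxy-6-methoxyacetophenone | CC(=O)c1c(O)cccc1OC | starting material
11 | (E)-3-(dimethylamino)-1-(2-hydroxy-6-methoxyphenyl)prop-2-en-1-one | CN(C)/C=C/C(=O)c1c(O)cccc1OC | intermediate
12 | 5-methoxychromone | COc1cccc2occc(=O)c12 | intermediate
13 | biaryl bis(6-bromomagnesiohexyl) reagent | COc1cc(CCCCCC[Mg]Br)cc(-c2cc(OC)c(OC)cc2CCCCCC[Mg]Br)c1OC | intermediate
14 | 2,2'-[(2',3',4,5-tetramethoxy-[1,1'-biphenyl]-2,5'-diyl)bis(hexane-6,1-diyl)]bis[5-methoxy-4-(trimethylsilyloxy)-2H-chromene], C2 centres unassigned (stereoisomer mixture) | COc1cccc2OC(CCCCCCc3cc(OC)c(OC)c(-c4cc(OC)c(OC)cc4CCCCCCC4C=C(O[Si](C)(C)C)c5c(OC)cccc5O4)c3)C=C(O[Si](C)(C)C)c12 | intermediate (not isolated)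
15 | 2,2'-[(2',3',4,5-tetramethoxy-[1,1'-biphenyl]-2,5'-diyl)bis(hexane-6,1-diyl)]bis(5-methoxychroman-4-one), C2 centres unassigned (stereoisomer mixture) | COc1cccc2OC(CCCCCCc3cc(OC)c(OC)c(-c4cc(OC)c(OC)cc4CCCCCCC4CC(=O)c5c(OC)cccc5O4)c3)CC(=O)c12 | intermediate
16 | bis(phenoxide) of (2E,2'E)-9,9'-(2',3',4,5-tetramethoxy-[1,1'-biphenyl]-2,5'-diyl)bis[1-(2-hydroxy-6-methoxyphenyl)non-2-en-1-one] (potassium counter-ions not drawn) | COc1cccc([O-])c1C(=O)/C=C/CCCCCCc1cc(OC)c(OC)c(-c2cc(OC)c(OC)cc2CCCCCC/C=C/C(=O)c2c([O-])cccc2OC)c1 | intermediate (not isolated)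
17 | 9,9'-(2',3',4,5-tetramethoxy-[1,1'-biphenyl]-2,5'-diyl)bis[1-(2-hydroxy-6-methoxyphenyl)nonan-1-one] | COc1cccc(O)c1C(=O)CCCCCCCCc1cc(OC)c(OC)c(-c2cc(OC)c(OC)cc2CCCCCCCCC(=O)c2c(O)cccc2OC)c1 | intermediate
18 | 9,9'-(2',3',4,5-tetrahydroxy-[1,1'-biphenyl]-2,5'-diyl)bis[1-(2,6-dihydroxyphenyl)nonan-1-one], achiral | O=C(CCCCCCCCc1cc(O)c(O)c(-c2cc(O)c(O)cc2CCCCCCCCC(=O)c2c(O)cccc2O)c1)c1c(O)cccc1O | target

**Count and risks**

Total step count: 11. Longest linear sequence: 9 steps (steps 1–5 and 8–11). The chromone branch (steps 6 and 7) joins at step 9.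

Steps most likely to fail:

1. Step 10 (labelled step). The E1cB opening may be slow, so that chromanone is recovered. Alternatively, hydroxide may add to the opened enone and the resulting β-hydroxy ketone may fragment by retro-aldol cleavage before hydrogen is delivered. The fallback uses known reactions, sets out from bis-Grignard 13 and comes back to the route at target 18. Copper-catalysed opening of β-propiolactone at its β-carbon by 13 (CuBr·SMe2 cat., THF/Me2S, −30 to 0 °C, then 1 M HCl) would give 9,9'-(2',3',4,5-tetramethoxy-[1,1'-biphenyl]-2,5'-diyl)dinonanoic acid F1. Amide coupling with N,O-dimethylhydroxylamine hydrochloride (EDC·HCl, Et3N, CH2Cl2) would give the bis(Weinreb amide) F2. 2,6-Dimethoxyphenyllithium (from 1,3-dimethoxybenzene and n-BuLi, THF, 0 °C; added at −78 to 0 °C) would add once to each amide to give the bis(2,6-dimethoxyphenyl ketone) F3. BBr3 (excess, CH2Cl2, −78 °C to rt) would then cleave all eight methyl ethers to give 18.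

2. Step 9 (key step). Uncatalysed 1,2-addition at the pyranone carbonyl may compete, one of the two ends may fail to add, or the enolate may open before it is silylated and take up a second alkyl group. The fallback sets out from 13 and comes back at bis-chromanone 15. Bouveault formylation of 13 with DMF (THF, 0 °C, then aq. HCl) would give 7,7'-(2',3',4,5-tetramethoxy-[1,1'-biphenyl]-2,5'-diyl)diheptanal F4. Kabbe condensation of F4 with acetophenone 10 (2.2 equiv, pyrrolidine, EtOH, 60–80 °C; enamine aldol condensation followed by oxa-Michael closure) would give 15 as the same stereoisomer mixture.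

3. Step 8. Wurtz-type coupling between a formed carbon–magnesium end and an unreacted carbon–bromine end may give oligomers, and insertion may stop at one end. The fallback sets out from dibromide 9 and comes back at 13. Finkelstein exchange (NaI, acetone, reflux) would give 2,5'-bis(6-iodohexyl)-2',3',4,5-tetramethoxy-1,1'-biphenyl F5. Iodine–lithium exchange (t-BuLi, 4.2 equiv, pentane/Et2O, −78 °C) would give the bis(6-lithiohexyl) compound F6. MgBr2·OEt2 (−78 to 0 °C) would transmetallate F6 to 13, so that alkyl halide and magnesium metal never meet.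

**Further compounds**

F1 | step 10 | 9,9'-(2',3',4,5-tetramethoxy-[1,1'-biphenyl]-2,5'-diyl)dinonanoic acid | COc1cc(CCCCCCCCC(=O)O)cc(-c2cc(OC)c(OC)cc2CCCCCCCCC(=O)O)c1OC
F2 | step 10 | 9,9'-(2',3',4,5-tetramethoxy-[1,1'-biphenyl]-2,5'-diyl)bis(N-methoxy-N-methylnonanamide) | COc1cc(CCCCCCCCC(=O)N(C)OC)cc(-c2cc(OC)c(OC)cc2CCCCCCCCC(=O)N(C)OC)c1OC
F3 | step 10 | 9,9'-(2',3',4,5-tetramethoxy-[1,1'-biphenyl]-2,5'-diyl)bis[1-(2,6-dimethoxyphenyl)nonan-1-one] | COc1cccc(OC)c1C(=O)CCCCCCCCc1cc(OC)c(OC)c(-c2cc(OC)c(OC)cc2CCCCCCCCC(=O)c2c(OC)cccc2OC)c1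
F4 | step 9 | 7,7'-(2',3',4,5-tetramethoxy-[1,1'-biphenyl]-2,5'-diyl)diheptanal | COc1cc(CCCCCCC=O)cc(-c2cc(OC)c(OC)cc2CCCCCCC=O)c1OC
F5 | step 8 | 2,5'-bis(6-iodohexyl)-2',3',4,5-tetramethoxy-1,1'-biphenyl | COc1cc(CCCCCCI)cc(-c2cc(OC)c(OC)cc2CCCCCCI)c1OC
F6 | step 8 | 2,5'-bis(6-lithiohexyl)-2',3',4,5-tetramethoxy-1,1'-biphenyl | COc1cc(CCCCCC[Li])cc(-c2cc(OC)c(OC)cc2CCCCCC[Li])c1OC
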